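Numbering: unit A is the 7-hydroxy-6,8-dimethoxycoumarin that carries the ether oxygen on C3 (unprimed). Unit B is the 6,8-dimethoxycoumarin bound through C7' (primed).
Cuts, in retrosynthetic order: benzyl from O7; lactone B at C3'=C4' and O1'–C2'; CH3 from O6'; C5'–C6' of arene B (retro-6π), with the dienylketene folded back to a cyclobutenone; C4a'–C8a' (vinyllithium plus squarate carbonyl); O–C7' (squaric ester chloride plus coumarin-3-ol); lactone A at C3=C4 and O1–C2.
Enabling feature: in arene B the neighbouring carbons C8a', C8', C7' and C6' all bear oxygen and are followed by C5'–H and the carbon-substituted C4a'. The four oxygenated carbons are the four ring carbons of squaric acid, and C4a'/C5' are the two carbons of a 1,1-disubstituted vinyl group.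
Forward order: arene A is bought and hydroxylated at the future C8a; lactone A closes; the coumarin-3-ol is hung on the flat four-membered ring; the C3 acrolein unit is added; arene B grows around the finished ether; lactone B closes; the benzyl group is removed.
Stereochemistry: none has to be set. The only stereocentres met on the way (a dibromide carbon and the cyclobutenone carbinol carbon) are racemic and are destroyed.

Key step: step 14

Remark: the target SMILES holds no stereocentre and its ether bridge rotates freely, so "single enantiomer" is read as the one achiral constitution drawn.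
Abbreviation: Cou = 7-(benzyloxy)-6,8-dimethoxy-2-oxo-2H-chromen-3-yl.

Step 1
Reactants: 1 syringaldehyde (4-hydroxy-3,5-dimethoxybenzaldehyde)
Product: 2 4-(benzyloxy)-3,5-dimethoxybenzaldehyde
Conditions: BnBr, K2CO3, DMF, 60 °C
Reagents that add atoms: benzyl bromide, BrCc1ccccc1
Why: Williamson ether synthesis on the acidic para-formyl phenol; the benzyl group should outlast acid, base, organolithium and heat until the last step.

Step 2
Reactants: 2 4-(benzyloxy)-3,5-dimethoxybenzaldehyde
Product: 3 4-(benzyloxy)-2-bromo-3,5-dimethoxybenzaldehyde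
Conditions: NBS, MeCN, rt, dark
Reagents that add atoms: N-bromosuccinimide, O=C1CCC(=O)N1Br
Why: Electrophilic aromatic bromination at one of the two equivalent free positions, each ortho to one methoxy group and para to the other, as is usual for 3,4,5-trialkoxybenzaldehydes; a polar medium without light disfavours radical attack on the benzylic CH2.

Step 3
Reactants: 3 4-(benzyloxy)-2-bromo-3,5-dimethoxybenzaldehyde
Product: 4 2-[4-(benzyloxy)-2-bromo-3,5-dimethoxyphenyl]-1,3-dioxolane
Conditions: HOCH2CH2OH, p-TsOH (cat.), toluene, reflux, Dean–Stark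
Reagents that add atoms: ethylene glycol, OCCO
Why: Acid-catalysed acetalisation driven by azeotropic removal of water hides the aldehyde from n-BuLi and from peroxide (Dakin oxidation) in step 4.

Step 4
Reactants: 4 2-[4-(benzyloxy)-2-bromo-3,5-dimethoxyphenyl]-1,3-dioxolane
Product: 8 4-(benzyloxy)-2-hydroxy-3,5-dimethoxybenzaldehyde, via aryllithium 5 (not isolated), via dimethyl arylboronate 6 (not isolated), via phenol dioxolane 7 (not isolated)
Conditions: n-BuLi, THF, −78 °C; B(OMe)3, −78 °C → rt; 30% H2O2, 2 M NaOH, 0 °C; Na2SO3; then 2 M HCl, rt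
Reagents that add atoms: n-butyllithium, [Li]CCCC (lithium in 5 only); trimethyl borate, COB(OC)OC (boron and its methoxy groups in 6 only); hydrogen peroxide, OO (phenol oxygen); water, O (aldehyde oxygen)
Why: Bromine–lithium exchange, borylation and alkaline peroxide oxidation (1,2-aryl shift from boron to oxygen) place the hydroxyl exactly where bromine stood, and acid releases the aldehyde only after the peroxide has been destroyed.

Step 5
Reactants: 8 4-(benzyloxy)-2-hydroxy-3,5-dimethoxybenzaldehyde; 9 N-acetylglycine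
Product: 10 N-[7-(benzyloxy)-6,8-dimethoxy-2-oxo-2H-chromen-3-yl]acetamide
Conditions: Ac2O, NaOAc, 115 °C
Reagents that add atoms: none
Why: Erlenmeyer–Plöchl condensation of the anhydride-activated glycine CH2 with the aldehyde, followed by acyl transfer to the ortho oxygen (Perkin-type coumarin closure), forms C3=C4 and O1–C2 in one operation, the standard entry to 3-acetamidocoumarins.

Step 6
Reactants: 10 N-[7-(benzyloxy)-6,8-dimethoxy-2-oxo-2H-chromen-3-yl]acetamide
Product: 12 7-(benzyloxy)-3-hydroxy-6,8-dimethoxy-2H-chromen-2-one (Cou-OH), via 3-aminocoumarin 11 (not isolated)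
Conditions: 3 M aq HCl, 1,4-dioxane, reflux, N2
Reagents that add atoms: water, O
Why: Acid hydrolysis of the enamide and then of the enamine (through its iminium tautomer) leaves the α-keto lactone, which rests as its enol, the established passage from 3-acetamido- to 3-hydroxycoumarins; dilute aqueous acid should spare the aryl benzyl ether.

Step 7
Reactants: 13 squaric acid (3,4-dihydroxycyclobut-3-ene-1,2-dione)
Product: 14 3,4-dichlorocyclobut-3-ene-1,2-dione
Conditions: SOCl2, DMF (cat.), toluene, reflux
Reagents that add atoms: thionyl chloride, O=S(Cl)Cl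
Why: Vilsmeier-catalysed conversion of the two vinylogous carboxylic acid hydroxyls into chlorides, the usual preparation of squaric dichloride.

Step 8
Reactants: 14 3,4-dichlorocyclobut-3-ene-1,2-dione
Product: 15 3-chloro-4-methoxycyclobut-3-ene-1,2-dione
Conditions: MeOH (1.0 equiv), CH2Cl2, 0 °C → rt, then evaporation
Reagents that add atoms: methanol, CO
Why: Addition–elimination at a vinylogous acid chloride; the first methoxy group donates into the ring and slows a second substitution, so one equivalent of methanol should stop at the ester chloride.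

Step 9
Reactants: 15 3-chloro-4-methoxycyclobut-3-ene-1,2-dione; 12 7-(benzyloxy)-3-hydroxy-6,8-dimethoxy-2H-chromen-2-one
Product: 16 3-(Cou-oxy)-4-methoxycyclobut-3-ene-1,2-dione
Conditions: i-Pr2NEt, CH2Cl2, −20 → 0 °C
Reagents that add atoms: none
Why: Addition–elimination of the phenol-like enol oxygen at the C–Cl carbon, the way squaric chlorides are known to esterify alcohols and phenols; this carbon (future C7') lies in a flat, open four-membered ring, chloride leaves far more readily than methoxide, and the hard electrophile favours O- over C4-attack.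

Step 10
Reactants: 17 acrolein diethyl acetal (3,3-diethoxyprop-1-ene)
Product: 18 (±)-2,3-dibromo-1,1-diethoxypropane
Conditions: Br2, CH2Cl2, −10 °C
Reagents that add atoms: bromine, BrBr
Why: Electrophilic addition of bromine to the alkene through a bromonium ion, with the acetal inert in the dry neutral medium; the new C2 stereocentre is racemic and is removed in step 11.

Step 11
Reactants: 18 (±)-2,3-dibromo-1,1-diethoxypropane
Product: 19 2-bromo-3,3-diethoxyprop-1-ene
Conditions: KOt-Bu (1.05 equiv), THF, 0 °C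
Reagents that add atoms: none
Why: E2 dehydrobromination removes the C2–H, acidified by bromine and the acetal carbon, with loss of the primary bromide, and a single equivalent of base at 0 °C should stop before the alkyne.

Step 12
Reactants: 19 2-bromo-3,3-diethoxyprop-1-ene; 16 3-(Cou-oxy)-4-methoxycyclobut-3-ene-1,2-dione
Product: 22 (±)-2-(Cou-oxy)-4-(3,3-diethoxyprop-1-en-2-yl)-4-hydroxy-3-methoxycyclobut-2-en-1-one, via vinyllithium 20 (not isolated), via lithium alkoxide 21 (not isolated)
Conditions: 19, n-BuLi (1.0 equiv), THF, −78 °C; cannulated into 16 (1.0 equiv), THF, −90 → −78 °C; AcOH in THF, −78 °C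
Reagents that add atoms: n-butyllithium, [Li]CCCC (lithium in 20 and 21 only)
Why: Proposed new method: 1,2-addition of an alkenyllithium to an alkyl aryl squarate is without precedent, but the carbonyl next to C–OMe is conjugated (O=C–C=C–OCou) only with the weak coumarinyloxy donor, whose lone pair is shared with the enol-lactone, whereas the other carbonyl is a genuine vinylogous methyl ester and is also the more shielded one, so the hard nucleophile should add irreversibly at the former at −78 °C, faster than it displaces aryloxide or touches the much less electrophilic lactone (inverse addition, no excess); the closest known reaction type is the regioselective 1,2-addition of organolithiums to unsymmetrical cyclobutenediones (3-alkoxy-4-alkyl, 3-alkoxy-4-amino) at the carbonyl that is not the better-stabilised vinylogous ester; the new carbinol centre is racemic and is erased in step 14.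

Step 13
Reactants: 22 (±)-2-(Cou-oxy)-4-(3,3-diethoxyprop-1-en-2-yl)-4-hydroxy-3-methoxycyclobut-2-en-1-one
Product: 23 (±)-2-(Cou-oxy)-4-(3,3-diethoxyprop-1-en-2-yl)-3-methoxy-4-(methoxymethoxy)cyclobut-2-en-1-one
Conditions: MOMCl, i-Pr2NEt, Bu4NI (cat.), CH2Cl2, 0 °C → rt
Reagents that add atoms: chloromethyl methyl ether, COCCl
Why: MOM protection of the tertiary cyclobutenol with a very reactive alkylating agent and a hindered amine, a usual way of capping 4-hydroxycyclobutenones; the aryloxy group now sits α to the carbonyl, out of reach of addition–elimination, and the excess base keeps the diethyl acetal safe.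

Step 14
Reactants: 23 (±)-2-(Cou-oxy)-4-(3,3-diethoxyprop-1-en-2-yl)-3-methoxy-4-(methoxymethoxy)cyclobut-2-en-1-one
Product: 26 7-(benzyloxy)-3-[4-(diethoxymethyl)-6-hydroxy-2-methoxy-3-(methoxymethoxy)phenoxy]-6,8-dimethoxy-2H-chromen-2-one, via dienylketene 24 (not isolated), via cyclohexadienone 25 (not isolated)
Conditions: degassed toluene (0.02 M), 110 °C, Ar
Reagents that add atoms: none
Why: Heat breaks the C1–C4 σ-bond of 23 in a conrotatory 4π electrocyclic opening in which the donor OMOM group turns outward (torquoselectivity), so the 3,3-diethoxyprop-1-en-2-yl group turns inward and the (Z)-dienylketene 24 arises with its vinyl CH2 beside the ketene carbon. A thermal disrotatory 6π electrocyclisation then joins the ketene carbon (future C6') to that CH2 (future C5'), closing the six-membered carbocycle of unit B as cyclohexa-2,4-dienone 25, and a proton shift from C5' to the carbonyl oxygen aromatises it to phenol 26. The closest known reaction type is the Moore rearrangement of squarate-derived 4-alkenyl-4-hydroxy- or 4-alkoxycyclobutenones to tetra-oxygenated hydroquinones and their monoethers. No stereocentre is created, and the racemic carbinol carbon of 23 becomes the planar C8a'. The step needs the right sense of rotation and closure onto carbon in preference to trapping of the ketene: the oxygen donor on C4 secures the first, while the absence of any free OH or NH in 23, the dilution and the unhindered terminal methylene secure the second. Since O8a' leaves the step as a MOM ether, only the C6' oxygen is free, oxidation to a quinone is blocked and the two para oxygens are already told apart.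

Step 15
Reactants: 26 7-(benzyloxy)-3-[4-(diethoxymethyl)-6-hydroxy-2-methoxy-3-(methoxymethoxy)phenoxy]-6,8-dimethoxy-2H-chromen-2-one
Product: 27 7-(benzyloxy)-3-[4-(diethoxymethyl)-2,6-dimethoxy-3-(methoxymethoxy)phenoxy]-6,8-dimethoxy-2H-chromen-2-one
Conditions: MeI, K2CO3, acetone, 40 °C, Ar
Reagents that add atoms: methyl iodide, CI
Why: Williamson methylation of the only free phenol (O6'), under conditions that leave the lactone, both acetals and the benzyl ether untouched.

Step 16
Reactants: 27 7-(benzyloxy)-3-[4-(diethoxymethyl)-2,6-dimethoxy-3-(methoxymethoxy)phenoxy]-6,8-dimethoxy-2H-chromen-2-one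
Product: 29 4-(Cou-oxy)-2-hydroxy-3,5-dimethoxybenzaldehyde, via MOM-protected aldehyde 28 (not isolated)
Conditions: 2 M aq HCl, THF, 50 °C
Reagents that add atoms: water, O
Why: Acid hydrolysis first of the electron-rich benzylic diethyl acetal and then of the aryl MOM ether, whose loss is favoured by hydrogen bonding of the freed phenol to the ortho formyl group; the benzyl ether and the aromatic-like 3-aryloxycoumarin linkage should resist dilute acid.

Step 17
Reactants: 29 4-(Cou-oxy)-2-hydroxy-3,5-dimethoxybenzaldehyde; 30 ethyl (triphenylphosphoranylidene)acetate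
Product: 32 7-(benzyloxy)-3-[(6,8-dimethoxy-2-oxo-2H-chromen-7-yl)oxy]-6,8-dimethoxy-2H-chromen-2-one, via E-cinnamate 31 (not isolated)
Conditions: N,N-diethylaniline, reflux (ca. 215 °C), Ar
Reagents that add atoms: none
Why: Wittig olefination with the stabilised ylide forms C3'=C4', and at this temperature E/Z isomerisation lets the ortho phenol close O1'–C2' with loss of ethanol, the standard one-pot coumarin synthesis from salicylaldehydes.

Step 18
Reactants: 32 7-(benzyloxy)-3-[(6,8-dimethoxy-2-oxo-2H-chromen-7-yl)oxy]-6,8-dimethoxy-2H-chromen-2-one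
Product: 33 3-[(6,8-dimethoxy-2-oxo-2H-chromen-7-yl)oxy]-7-hydroxy-6,8-dimethoxy-2H-chromen-2-one (CNP0278842.0)
Conditions: BCl3, pentamethylbenzene, CH2Cl2, −78 °C; then H2O
Reagents that add atoms: none
Why: Lewis-acid debenzylation with a non-basic cation scavenger (the benzyl cation is taken up by Friedel–Crafts alkylation of pentamethylbenzene); at −78 °C the four methyl ethers, the bridging ether, both lactones and the C3'=C4' double bond, which hydrogenolysis might saturate, should stay intact.

Compound list
1 | syringaldehyde | COc1cc(C=O)cc(OC)c1O | starting material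
2 | 4-(benzyloxy)-3,5-dimethoxybenzaldehyde | COc1cc(C=O)cc(OC)c1OCc1ccccc1 | intermediate
3 | 4-(benzyloxy)-2-bromo-3,5-dimethoxybenzaldehyde | COc1cc(C=O)c(Br)c(OC)c1OCc1ccccc1 | intermediate
4 | 2-[4-(benzyloxy)-2-bromo-3,5-dimethoxyphenyl]-1,3-dioxolane | COc1cc(C2OCCO2)c(Br)c(OC)c1OCc1ccccc1 | intermediate
5 | [3-(benzyloxy)-6-(1,3-dioxolan-2-yl)-2,4-dimethoxyphenyl]lithium | COc1cc(C2OCCO2)c([Li])c(OC)c1OCc1ccccc1 | intermediate
6 | dimethyl [3-(benzyloxy)-6-(1,3-dioxolan-2-yl)-2,4-dimethoxyphenyl]boronate | COc1cc(C2OCCO2)c(B(OC)OC)c(OC)c1OCc1ccccc1 | intermediate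
7 | 3-(benzyloxy)-6-(1,3-dioxolan-2-yl)-2,4-dimethoxyphenol | COc1cc(C2OCCO2)c(O)c(OC)c1OCc1ccccc1 | intermediate
8 | 4-(benzyloxy)-2-hydroxy-3,5-dimethoxybenzaldehyde | COc1cc(C=O)c(O)c(OC)c1OCc1ccccc1 | intermediate
9 | N-acetylglycine | CC(=O)NCC(O)=O | starting material
10 | N-[7-(benzyloxy)-6,8-dimethoxy-2-oxo-2H-chromen-3-yl]acetamide | CC(=O)Nc1cc2cc(OC)c(OCc3ccccc3)c(OC)c2oc1=O | intermediate
11 | 3-amino-7-(benzyloxy)-6,8-dimethoxy-2H-chromen-2-one | Nc1cc2cc(OC)c(OCc3ccccc3)c(OC)c2oc1=O | intermediate
12 | 7-(benzyloxy)-3-hydroxy-6,8-dimethoxy-2H-chromen-2-one | Oc1cc2cc(OC)c(OCc3ccccc3)c(OC)c2oc1=O | intermediate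
13 | squaric acid | OC1=C(O)C(=O)C1=O | starting material
14 | 3,4-dichlorocyclobut-3-ene-1,2-dione | ClC1=C(Cl)C(=O)C1=O | intermediate
15 | 3-chloro-4-methoxycyclobut-3-ene-1,2-dione | COC1=C(Cl)C(=O)C1=O | intermediate
16 | 3-{[7-(benzyloxy)-6,8-dimethoxy-2-oxo-2H-chromen-3-yl]oxy}-4-methoxycyclobut-3-ene-1,2-dione | COC1=C(Oc2cc3cc(OC)c(OCc4ccccc4)c(OC)c3oc2=O)C(=O)C1=O | intermediate
17 | acrolein diethyl acetal | C=CC(OCC)OCC | starting material
18 | 2,3-dibromo-1,1-diethoxypropane (racemic) | CCOC(OCC)C(Br)CBr | intermediate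
19 | 2-bromo-3,3-diethoxyprop-1-ene | C=C(Br)C(OCC)OCC | intermediate
20 | (3,3-diethoxyprop-1-en-2-yl)lithium | [Li]C(=C)C(OCC)OCC | intermediate
21 | lithium alkoxide of 22 (racemic) | [Li]OC1(C(=C)C(OCC)OCC)C(OC)=C(Oc2cc3cc(OC)c(OCc4ccccc4)c(OC)c3oc2=O)C1=O | intermediate
22 | 2-{[7-(benzyloxy)-6,8-dimethoxy-2-oxo-2H-chromen-3-yl]oxy}-4-(3,3-diethoxyprop-1-en-2-yl)-4-hydroxy-3-methoxycyclobut-2-en-1-one (racemic) | OC1(C(=C)C(OCC)OCC)C(OC)=C(Oc2cc3cc(OC)c(OCc4ccccc4)c(OC)c3oc2=O)C1=O | intermediate
23 | 2-{[7-(benzyloxy)-6,8-dimethoxy-2-oxo-2H-chromen-3-yl]oxy}-4-(3,3-diethoxyprop-1-en-2-yl)-3-methoxy-4-(methoxymethoxy)cyclobut-2-en-1-one (racemic) | COCOC1(C(=C)C(OCC)OCC)C(OC)=C(Oc2cc3cc(OC)c(OCc4ccccc4)c(OC)c3oc2=O)C1=O | intermediate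
24 | (Z)-dienylketene, 2-(Cou-oxy)-5-(diethoxymethyl)-3-methoxy-4-(methoxymethoxy)hexa-1,3,5-trien-1-one | O=C=C(Oc1cc2cc(OC)c(OCc3ccccc3)c(OC)c2oc1=O)/C(OC)=C(OCOC)\C(=C)C(OCC)OCC | intermediate
25 | 2-(Cou-oxy)-5-(diethoxymethyl)-3-methoxy-4-(methoxymethoxy)cyclohexa-2,4-dien-1-one | O=C1CC(C(OCC)OCC)=C(OCOC)C(OC)=C1Oc1cc2cc(OC)c(OCc3ccccc3)c(OC)c2oc1=O | intermediate
26 | 7-(benzyloxy)-3-[4-(diethoxymethyl)-6-hydroxy-2-methoxy-3-(methoxymethoxy)phenoxy]-6,8-dimethoxy-2H-chromen-2-one | COCOc1c(OC)c(Oc2cc3cc(OC)c(OCc4ccccc4)c(OC)c3oc2=O)c(O)cc1C(OCC)OCC | intermediate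
27 | 7-(benzyloxy)-3-[4-(diethoxymethyl)-2,6-dimethoxy-3-(methoxymethoxy)phenoxy]-6,8-dimethoxy-2H-chromen-2-one | COCOc1c(OC)c(Oc2cc3cc(OC)c(OCc4ccccc4)c(OC)c3oc2=O)c(OC)cc1C(OCC)OCC | intermediate
28 | 4-{[7-(benzyloxy)-6,8-dimethoxy-2-oxo-2H-chromen-3-yl]oxy}-3,5-dimethoxy-2-(methoxymethoxy)benzaldehyde | COCOc1c(OC)c(Oc2cc3cc(OC)c(OCc4ccccc4)c(OC)c3oc2=O)c(OC)cc1C=O | intermediate
29 | 4-{[7-(benzyloxy)-6,8-dimethoxy-2-oxo-2H-chromen-3-yl]oxy}-2-hydroxy-3,5-dimethoxybenzaldehyde | Oc1c(OC)c(Oc2cc3cc(OC)c(OCc4ccccc4)c(OC)c3oc2=O)c(OC)cc1C=O | intermediate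
30 | ethyl (triphenylphosphoranylidene)acetate | CCOC(=O)C=P(c1ccccc1)(c1ccccc1)c1ccccc1 | starting material
31 | ethyl (E)-3-[4-(Cou-oxy)-2-hydroxy-3,5-dimethoxyphenyl]prop-2-enoate | CCOC(=O)/C=C/c1cc(OC)c(Oc2cc3cc(OC)c(OCc4ccccc4)c(OC)c3oc2=O)c(OC)c1O | intermediate
32 | 7-(benzyloxy)-3-[(6,8-dimethoxy-2-oxo-2H-chromen-7-yl)oxy]-6,8-dimethoxy-2H-chromen-2-one | COc1cc2cc(Oc3c(OC)cc4ccc(=O)oc4c3OC)c(=O)oc2c(OC)c1OCc1ccccc1 | intermediate
33 | 3-[(6,8-dimethoxy-2-oxo-2H-chromen-7-yl)oxy]-7-hydroxy-6,8-dimethoxy-2H-chromen-2-one | COc1cc2cc(Oc3c(OC)cc4ccc(=O)oc4c3OC)c(=O)oc2c(OC)c1O | target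

Total step count: 18. Longest linear sequence: 14 (steps 1–6, 9, 12–18).

Steps most likely to fail

Step 12. The vinyllithium may attack the wrong carbonyl, displace the aryloxide by addition–elimination, or open lactone A. The fallback uses known chemistry only, gives up the benzannulation and builds lactone A around the ether oxygen; it sets out from 8 and comes back at 32. Salicylaldehyde 8 is taken through the same Wittig–lactonisation with 30 to 7-(benzyloxy)-6,8-dimethoxycoumarin F1. This is debenzylated (BCl3, pentamethylbenzene) to isofraxidin F2. The crowded phenol is then O-alkylated with tert-butyl bromoacetate (K2CO3, acetone), where it only has to meet a primary bromide, to give tert-butyl (6,8-dimethoxy-2-oxo-2H-chromen-7-yl)oxyacetate F3, which TFA cleaves to (6,8-dimethoxy-2-oxo-2H-chromen-7-yl)oxyacetic acid F4. A Perkin-type condensation of F4 with a second portion of 8 (Ac2O, Et3N, 120 °C), the classical entry to 3-aryloxycoumarins, should give 32.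

Step 9. The activated aryl ester may hydrolyse, exchange its alkoxy and aryloxy groups, or suffer a second substitution while it is formed and isolated. The fallback makes the O–CH3 bond last, by SN2 at carbon instead of acyl-type substitution at the ring; it sets out from 14 and 12 and comes back at 16. Dichloride 14 takes one equivalent of 12 (i-Pr2NEt, CH2Cl2, −40 °C) to give 3-chloro-4-(Cou-oxy)cyclobut-3-ene-1,2-dione F5. Its remaining chloride is exchanged in wet THF to give the strongly acidic 3-(Cou-oxy)-4-hydroxycyclobut-3-ene-1,2-dione F6. O-methylation of the silver salt of F6 (Ag2O, MeI, MeCN) should give 16.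

Step 14. Ring opening of the MOM ether may be sluggish, methoxymethyl or ethoxy groups may be lost thermally at the temperature required, or the ketene may oligomerise. The fallback tells the two phenols apart by chelation instead of a protecting group; it sets out from 22 and comes back at 29. The unprotected carbinol 22, whose free hydroxyl is the stronger outward-rotating donor, is heated in degassed dioxane (100 °C, Ar) to give the hydroquinone 7-(benzyloxy)-3-[4-(diethoxymethyl)-3,6-dihydroxy-2-methoxyphenoxy]-6,8-dimethoxy-2H-chromen-2-one F7. This is hydrolysed without exposure to air (1 M HCl, THF) to 4-(Cou-oxy)-2,5-dihydroxy-3-methoxybenzaldehyde F8. Monomethylation of the hydroxyl that is not hydrogen-bonded to the formyl group (MeI, 1 equiv, Li2CO3, DMF, 40 °C) should give 29.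

Further compounds
F1 | step 12 | 7-(benzyloxy)-6,8-dimethoxy-2H-chromen-2-one | COc1cc2ccc(=O)oc2c(OC)c1OCc1ccccc1
F2 | step 12 | isofraxidin (7-hydroxy-6,8-dimethoxy-2H-chromen-2-one) | COc1cc2ccc(=O)oc2c(OC)c1O
F3 | step 12 | tert-butyl (6,8-dimethoxy-2-oxo-2H-chromen-7-yl)oxyacetate | COc1cc2ccc(=O)oc2c(OC)c1OCC(=O)OC(C)(C)C
F4 | step 12 | (6,8-dimethoxy-2-oxo-2H-chromen-7-yl)oxyacetic acid | COc1cc2ccc(=O)oc2c(OC)c1OCC(=O)O
F5 | step 9 | 3-chloro-4-{[7-(benzyloxy)-6,8-dimethoxy-2-oxo-2H-chromen-3-yl]oxy}cyclobut-3-ene-1,2-dione | ClC1=C(Oc2cc3cc(OC)c(OCc4ccccc4)c(OC)c3oc2=O)C(=O)C1=O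
F6 | step 9 | 3-{[7-(benzyloxy)-6,8-dimethoxy-2-oxo-2H-chromen-3-yl]oxy}-4-hydroxycyclobut-3-ene-1,2-dione | OC1=C(Oc2cc3cc(OC)c(OCc4ccccc4)c(OC)c3oc2=O)C(=O)C1=O
F7 | step 14 | 7-(benzyloxy)-3-[4-(diethoxymethyl)-3,6-dihydroxy-2-methoxyphenoxy]-6,8-dimethoxy-2H-chromen-2-one | Oc1c(OC)c(Oc2cc3cc(OC)c(OCc4ccccc4)c(OC)c3oc2=O)c(O)cc1C(OCC)OCC
F8 | step 14 | 4-{[7-(benzyloxy)-6,8-dimethoxy-2-oxo-2H-chromen-3-yl]oxy}-2,5-dihydroxy-3-methoxybenzaldehyde | O=Cc1cc(O)c(Oc2cc3cc(OC)c(OCc4ccccc4)c(OC)c3oc2=O)c(OC)c1O
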